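**Retrosynthetic overview** (halimane numbering: ring B = C5–C10, ring A = C1–C5/C10, chain C11–C16, CH2O = C24)
1. The sulfate goes on last. C14–C15 is cut by a light-driven decarboxylative Giese addition of the opened γ-lactone to 4-vinylbutenolide.
2. C11–C12 is cut by a light-driven Co/Ni coupling of two strained rings. One is a cyclopropanol (C11 homoenolate). The other is the cyclopropane-lactone from (R)-epichlorohydrin (C12, C13, C24).
3. C1=C10 is cut by a keto-aldehyde McMurry closure of ring A after the fragment union.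
4. C9 is set by face-selective cyclopropanation of the 9-methyl enolate. C4 and C5 come from Cu-catalysed conjugate addition to (S)-pulegone followed by equilibration.
5. Ring order: B is bought, then a temporary cyclopropane, then A. The butenolide is attached intact.

**Assumption:** (S)-(−)-pulegone, (R)-epichlorohydrin, the dioxolanylethyl Grignard solution and 4-bromofuran-2(5H)-one are purchased, and the target is delivered as the drawn free hydrogen sulfate, released cold from its pyridinium salt.

Step 1
Reactants: 1 (S)-(−)-pulegone; 2 [2-(1,3-dioxolan-2-yl)ethyl]magnesium bromide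
Product: 4 (2R,5S)-2-[4-(1,3-dioxolan-2-yl)-2-methylbutan-2-yl]-5-methylcyclohexan-1-one (side chain and methyl trans, both equatorial), via bromomagnesium enolate 3 (not isolated)
Conditions: CuBr·SMe2 (10 mol %), THF, −20 → 0 °C; aq NH4Cl; KOH (cat.), EtOH, reflux
Reagents that add atoms: none
Why: Copper-catalysed conjugate addition, as in the 8-substituted menthone series, builds quaternary C4, and base equilibration puts the tert-alkyl group equatorial and trans to the purchased C8 methyl, which sets C5 (about 85:15, minor epimer recycled).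

Step 2
Reactants: 4
Product: 6 (2R,5S,6R)-2-[4-(1,3-dioxolan-2-yl)-2-methylbutan-2-yl]-5,6-dimethylcyclohexan-1-one (all-equatorial major epimer; the C6 epimer is equally usable), via kinetic lithium enolate 5 (not isolated)
Conditions: LDA, THF, −78 °C; MeI, −78 → 0 °C
Reagents that add atoms: iodomethane, CI
Why: Kinetic enolate alkylation works because only the C9 methylene is accessible (C5–H is shielded by the tert-alkyl group), and the new C9 centre is erased again in step 3.

Step 3
Reactants: 6
Product: 9 (1S,2R,5S,6S)-2-[4-(1,3-dioxolan-2-yl)-2-methylbutan-2-yl]-5,6-dimethylbicyclo[4.1.0]heptan-1-ol (CH2 bridge = C11, cis to the C5 methyl and trans to the C2 side chain), via tetrasubstituted lithium enolate 7 (not isolated), via lithium cyclopropanolate 8 (not isolated)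
Conditions: LDA, THF, 0 °C; Sm, CH2I2, THF, −78 °C → rt; aq NH4Cl
Reagents that add atoms: diiodomethane, ICI
Why: This is a Simmons–Smith-type samarium-carbenoid cyclopropanation of a lithium enolate, in which CH2 should add to the chair-like enolate on the face opposite the C5 tert-alkyl group (the axial-attack face), fixing quaternary C9 with C11 cis to the C8 methyl.

Step 4
Reactants: 10 (R)-epichlorohydrin; 11 diethyl malonate
Product: 12 ethyl (1S,5R)-2-oxo-3-oxabicyclo[3.1.0]hexane-1-carboxylate
Conditions: NaOEt, EtOH, reflux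
Reagents that add atoms: none
Why: This known domino sequence of malonate alkylation, 3-exo-tet epoxide opening and lactonisation replaces the C–O bond of the bought stereocentre by C–C with clean inversion, which delivers C13.

Step 5
Reactants: 9; 12
Product: 13 ethyl (4R)-4-{2-[(1S,3R,6S)-3-[4-(1,3-dioxolan-2-yl)-2-methylbutan-2-yl]-1,6-dimethyl-2-oxocyclohexyl]ethyl}-2-oxotetrahydrofuran-3-carboxylate (epimers at lactone C3)
Conditions: Co(dmgH)2(py)Cl (10 mol %), NiBr2·glyme/dtbbpy (10 mol %), Zn (20 mol %, initiator), Cs2CO3 (20 mol %), DMA, 450 nm LEDs, 25 °C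
Reagents that add atoms: none
Why: Proposed new method: a redox-neutral, light-driven Co/Ni coupling of a donor cyclopropanol with an acceptor cyclopropane, in which cobaloxime(I) opens 12 by SN2 at its unhindered CH2 (the site cuprates attack, C13 untouched), blue light homolyses the Co–C bond to the primary C12 radical, the Ni(II) alkoxide of 9 undergoes two-electron β-carbon elimination of the less substituted C10–C11 bond to a neopentyl homoenolate that has no β-hydrogen and avoids the rearrangement-prone free C11 radical, radical capture and C(sp3)–C(sp3) reductive elimination form C11–C12, Ni(I) returns Co(II) to Co(I), and the O–H proton ends on the malonate carbon; the closest known reaction types are light-driven cobalt(I) ring-opening/radical reactions of strained electrophiles (also in tandem with nickel) and nickel-catalysed β-alkylation of cyclopropanol homoenolates with alkyl-radical precursors.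

Step 6
Reactants: 13
Product: 15 4-methyl-4-[(1R,3S,4S)-3,4-dimethyl-2-oxo-3-{2-[(3R)-5-oxotetrahydrofuran-3-yl]ethyl}cyclohexyl]pentanal, via acetal lactone 14 (not isolated)
Conditions: LiCl, DMSO–H2O, 140 °C; then 1 M HCl, THF, rt
Reagents that add atoms: water, O
Why: Krapcho dealkoxycarbonylation, as practised on 4-alkyl analogues of this lactone ester, removes the activating ester and merges the C14 epimers, and mild acetal hydrolysis then frees the C1 aldehyde without aldol or C5 epimerisation.

Step 7
Reactants: 15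
Product: 16 (4R)-4-{2-[(1S,2S,4aR)-1,2,5,5-tetramethyl-1,2,3,4,4a,5,6,7-octahydronaphthalen-1-yl]ethyl}dihydrofuran-2(3H)-one
Conditions: TiCl3(DME)1.5, Zn–Cu, DME, reflux, syringe-pump addition
Reagents that add atoms: none
Why: Intramolecular McMurry coupling of the 1,6-keto-aldehyde closes ring A and can place the alkene only at C1=C10, while slow addition to excess low-valent titanium consumes the ketone before C5 can epimerise and before the lactone reacts.

Step 8
Reactants: 17 4-bromofuran-2(5H)-one
Product: 18 4-vinylfuran-2(5H)-one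
Conditions: Pd(PPh3)4 (5 mol %), BHT, dioxane, 80 °C
Reagents that add atoms: tributyl(vinyl)stannane, C=C[Sn](CCCC)(CCCC)CCCC
Why: Stille coupling of the activated vinylogous acyl bromide gives the known radical acceptor, which is used at once with inhibitor present.

Step 9
Reactants: 16; 18
Product: 20 4-{(4S)-4-(hydroxymethyl)-6-[(1S,2S,4aR)-1,2,5,5-tetramethyl-1,2,3,4,4a,5,6,7-octahydronaphthalen-1-yl]hexyl}furan-2(5H)-one, via cesium (3R)-3-(hydroxymethyl)-5-[(1S,2S,4aR)-1,2,5,5-tetramethyl-1,2,3,4,4a,5,6,7-octahydronaphthalen-1-yl]pentanoate 19 (not isolated)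
Conditions: CsOH·H2O (1.0 equiv), THF–H2O, rt, evaporate; Fe(NO3)3·9H2O/di(2-picolyl)amine (10 mol %), MeCN–H2O, 427 nm LEDs, rt
Reagents that add atoms: none
Why: The γ-hydroxy carboxylate salt cannot relactonise, Fe(III)–carboxylate LMCT photolysis expels CO2 to give the primary C14 radical, and decarboxylative Giese addition to the vinyl terminus of 18 followed by Fe(II) reduction and protonation gives the β-alkyl butenolide, with C13 (β to the radical) untouched.

Step 10
Reactants: 20
Product: 22 (2S)-5-(5-oxo-2,5-dihydrofuran-3-yl)-2-{2-[(1S,2S,4aR)-1,2,5,5-tetramethyl-1,2,3,4,4a,5,6,7-octahydronaphthalen-1-yl]ethyl}pentyl hydrogen sulfate, via pyridinium sulfate 21 (not isolated)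
Conditions: SO3·pyridine, pyridine, 0 °C → rt; Dowex 50W (H+), MeOH–H2O, 0 °C
Reagents that add atoms: sulfur trioxide–pyridine complex, [O-]S(=O)(=O)[n+]1ccccc1
Why: O-sulfation of the only hydroxyl group with SO3·pyridine is mild enough for both the butenolide and the trisubstituted alkene, and cold proton exchange gives the free acid.

**Compound list**
1 | (S)-(−)-pulegone | C[C@H]1CCC(=C(C)C)C(=O)C1 | starting material
2 | [2-(1,3-dioxolan-2-yl)ethyl]magnesium bromide | Br[Mg]CCC1OCCO1 | starting material
3 | bromomagnesium enolate (C5=C10) of 4 | C[C@H]1CCC(C(C)(C)CCC2OCCO2)=C(O[Mg]Br)C1 | intermediate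
4 | (2R,5S)-2-[4-(1,3-dioxolan-2-yl)-2-methylbutan-2-yl]-5-methylcyclohexan-1-one | C[C@H]1CC[C@H](C(C)(C)CCC2OCCO2)C(=O)C1 | intermediate
5 | kinetic lithium enolate (C9=C10) of 4 | C[C@H]1CC[C@H](C(C)(C)CCC2OCCO2)C(O[Li])=C1 | intermediate
6 | (2R,5S,6R)-2-[4-(1,3-dioxolan-2-yl)-2-methylbutan-2-yl]-5,6-dimethylcyclohexan-1-one | C[C@H]1CC[C@H](C(C)(C)CCC2OCCO2)C(=O)[C@@H]1C | intermediate
7 | tetrasubstituted lithium enolate (C9=C10) of 6 | C[C@H]1CC[C@H](C(C)(C)CCC2OCCO2)C(O[Li])=C1C | intermediate
8 | lithium salt of cyclopropanol 9 | C[C@H]1CC[C@H](C(C)(C)CCC2OCCO2)[C@@]3(O[Li])C[C@@]13C | intermediate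
9 | (1S,2R,5S,6S)-2-[4-(1,3-dioxolan-2-yl)-2-methylbutan-2-yl]-5,6-dimethylbicyclo[4.1.0]heptan-1-ol | C[C@H]1CC[C@H](C(C)(C)CCC2OCCO2)[C@@]3(O)C[C@@]13C | intermediate
10 | (R)-epichlorohydrin | ClC[C@H]1CO1 | starting material
11 | diethyl malonate | CCOC(=O)CC(=O)OCC | starting material
12 | ethyl (1S,5R)-2-oxo-3-oxabicyclo[3.1.0]hexane-1-carboxylate | O=C1OC[C@@H]2C[C@]12C(=O)OCC | intermediate
13 | coupled keto acetal lactone ester (5R,8S,9S,13R) | C[C@H]1CC[C@H](C(C)(C)CCC2OCCO2)C(=O)[C@@]1(C)CC[C@H]3COC(=O)C3C(=O)OCC | intermediate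
14 | (4R)-4-{2-[(1S,3R,6S)-3-[4-(1,3-dioxolan-2-yl)-2-methylbutan-2-yl]-1,6-dimethyl-2-oxocyclohexyl]ethyl}dihydrofuran-2(3H)-one | C[C@H]1CC[C@H](C(C)(C)CCC2OCCO2)C(=O)[C@@]1(C)CC[C@H]3COC(=O)C3 | intermediate
15 | keto aldehyde lactone (C1 aldehyde, C10 ketone) | C[C@H]1CC[C@H](C(C)(C)CCC=O)C(=O)[C@@]1(C)CC[C@H]2COC(=O)C2 | intermediate
16 | decalin lactone | C[C@H]1CC[C@H]2C(=CCCC2(C)C)[C@@]1(C)CC[C@H]3COC(=O)C3 | intermediate
17 | 4-bromofuran-2(5H)-one | BrC1=CC(=O)OC1 | starting material
18 | 4-vinylfuran-2(5H)-one | C=CC1=CC(=O)OC1 | intermediate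
19 | cesium γ-hydroxy carboxylate from 16 | C[C@H]1CC[C@H]2C(=CCCC2(C)C)[C@@]1(C)CC[C@@H](CO)CC(=O)[O-].[Cs+] | intermediate
20 | butenolide alcohol | C[C@H]1CC[C@H]2C(=CCCC2(C)C)[C@@]1(C)CC[C@H](CCCC1=CC(=O)OC1)CO | intermediate
21 | pyridinium salt of 22 | C[C@H]1CC[C@H]2C(=CCCC2(C)C)[C@@]1(C)CC[C@H](CCCC1=CC(=O)OC1)COS(=O)(=O)[O-].c1cc[nH+]cc1 | intermediate
22 | CNP0360075.1 | C[C@H]1CC[C@H]2C(=CCCC2(C)C)[C@@]1(C)CC[C@H](CCCC1=CC(=O)OC1)COS(=O)(=O)O | target

**Total step count:** 10. **Longest linear sequence:** 8 (steps 1, 2, 3, 5, 6, 7, 9, 10).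

**Three steps most likely to fail**

Step 5 (the new Co/Ni coupling). Protonolysis of the homoenolate to the gem-dimethyl ketone, or slow capture at the neopentyl nickel centre, could win over coupling. The fallback uses known chemistry, sets out from 12 and from ketone 6 (as enolate 7), and rejoins at 14.
- 12 is opened at the cyclopropane CH2 with vinylmagnesium bromide/CuI to give ethyl (4R)-4-allyl-2-oxotetrahydrofuran-3-carboxylate F3.
- Krapcho dealkoxycarbonylation gives (R)-4-allyldihydrofuran-2(3H)-one F4.
- Ozonolysis with NaBH4 work-up gives (R)-4-(2-hydroxyethyl)dihydrofuran-2(3H)-one F5, which is used at once.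
- An Appel reaction gives (S)-4-(2-iodoethyl)dihydrofuran-2(3H)-one F6.
- Enolate 7 (LDA, then DMPU) is alkylated with F6, axially and trans to the C5 side chain, to give 14.

Step 7 (McMurry). The ketone lies between quaternary C9 and the neopentyl C5, and the lactone is only semi-compatible with low-valent titanium. The fallback sets out from 15 and rejoins at 16.
- SmI2 in THF effects intramolecular pinacol coupling to the cis-1,10-diol F7.
- Thiocarbonyldiimidazole gives the cyclic thionocarbonate F8.
- Corey–Winter elimination with P(OMe)3 releases the C1=C10 alkene regiospecifically.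

Step 3 (direct enolate cyclopropanation). Enolisation of the hindered methine may be slow, and the carbenoid may react poorly or with low facial bias. The fallback sets out from 6 and rejoins at 9.
- Thermodynamic silylation (TMSOTf, Et3N) gives the tetrasubstituted trimethylsilyl enol ether F1.
- Furukawa cyclopropanation (Et2Zn, CH2I2) of the isolated enol ether gives the siloxycyclopropane F2.
- K2CO3/MeOH removes the silyl group to give 9.

**Further compounds**
F1 | step 3 | trimethylsilyl enol ether (C9=C10) of 6 | C[C@H]1CC[C@H](C(C)(C)CCC2OCCO2)C(O[Si](C)(C)C)=C1C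
F2 | step 3 | trimethylsilyl ether of cyclopropanol 9 | C[C@H]1CC[C@H](C(C)(C)CCC2OCCO2)[C@@]3(O[Si](C)(C)C)C[C@@]13C
F3 | step 5 | ethyl (4R)-4-allyl-2-oxotetrahydrofuran-3-carboxylate | C=CC[C@H]1COC(=O)C1C(=O)OCC
F4 | step 5 | (R)-4-allyldihydrofuran-2(3H)-one | C=CC[C@H]1COC(=O)C1
F5 | step 5 | (R)-4-(2-hydroxyethyl)dihydrofuran-2(3H)-one | OCC[C@H]1COC(=O)C1
F6 | step 5 | (S)-4-(2-iodoethyl)dihydrofuran-2(3H)-one | ICC[C@H]1COC(=O)C1
F7 | step 7 | cis-1,10-diol from pinacol closure of 15 (either cis pair serves) | C[C@H]1CC[C@H]2C(O)(C(O)CCC2(C)C)[C@@]1(C)CC[C@H]3COC(=O)C3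
F8 | step 7 | cyclic 1,10-thionocarbonate of F7 | C[C@H]1CC[C@H]2C3(OC(=S)OC3CCC2(C)C)[C@@]1(C)CC[C@H]4COC(=O)C4
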